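**Retrosynthetic overview**

1. Locants: spiro[4.5]decane numbering, C1–C4 = cyclopentane (C1 carries the side chain, C4 the methyl), C5 = spiro carbon, C6–C10 = cyclohexene (C7=C8, C8 methyl, C9 carbinol). The target is traced back to a C2-keto, C9-epimeric silyl ether by deoxygenation at C2 and Mitsunobu inversion at C9.
2. Key disconnection: the C2–C3 bond of the cyclopentane (intramolecular hydroacylation, C2 = acyl carbon, C3 = terminal alkene carbon) together with C1–C5 (Claisen rearrangement). Both bonds, the spiro centre and the stereocentres C1, C4 and C5 arise in one operation from a monocyclic allyl vinyl ether.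
3. Enabling feature: the five-membered ring C1–C2–C3–C4–C5 is a latent 4-methylpent-4-enal (C2 as CHO on C1, quaternary C5, C4(CH3)=C3H2). A quaternary C5 that carries this isopropenyl unit next to a formyl-bearing C1 is the product pattern of a [3,3] shift of a 2-(cyclohexylidene)propyl 1-alkenyl ether. The C9 oxygen, 1,3 to C5 in the six-membered ring, steers the face of the shift.
4. The allyl vinyl ether comes from an exocyclic allylic alcohol (all ten carbons from (R)-carvone; C9 set by Luche reduction, the old C5 centre erased) and the methyl enol ether of the side-chain aldehyde (from (R)-citronellal by allylic oxidation and asymmetric hydrogenation).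
5. Ring order: the cyclohexene ring is carried intact from carvone; the cyclopentane ring is closed last, in the key step.

Key step: step 12

Assumption: the sense of induction is governed by the ligand for the chiral iridium catalyst (step 8) and the chiral rhodium catalyst (step 12); in each case one calibration run settles the choice of enantiomer.

**Route**

Step 1
Reactants: 1 (R)-(−)-carvone, (5R)-2-methyl-5-(prop-1-en-2-yl)cyclohex-2-en-1-one
Product: 2 (1R,5R)-cis-carveol, (1R,5R)-2-methyl-5-(prop-1-en-2-yl)cyclohex-2-en-1-ol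
Conditions: NaBH4, CeCl3·7H2O, MeOH, 0 °C
Reagents that add atoms: none
Why: Luche 1,2-reduction of the enone should deliver hydride axially, anti to the isopropenyl-bearing centre, so that this centre of carvone sets the new carbinol centre (cis alcohol), the later C9 control element.

Step 2
Reactants: 2 (1R,5R)-cis-carveol
Product: 3 tert-butyl(dimethyl){[(1R,5R)-2-methyl-5-(prop-1-en-2-yl)cyclohex-2-en-1-yl]oxy}silane
Conditions: TBSCl, imidazole, DMF, 25 °C
Reagents that add atoms: tert-butyl(chloro)dimethylsilane, CC(C)(C)[Si](C)(C)Cl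
Why: Standard silyl ether formation installs the bulky group that later shields one ring face; no stereocentre is touched.

Step 3
Reactants: 3 silyl ether of cis-carveol
Product: 5 1-[(1R,5R)-5-{[tert-butyl(dimethyl)silyl]oxy}-4-methylcyclohex-3-en-1-yl]ethan-1-one, via vicinal diol 4 (not isolated)
Conditions: OsO4 (cat.), NaIO4, 2,6-lutidine, 1,4-dioxane/H2O, 25 °C
Reagents that add atoms: osmium tetroxide, O=[Os](=O)(=O)=O (catalytic oxygen transfer); sodium periodate, [Na+].[O-]I(=O)(=O)=O (terminal oxidant)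
Why: Lemieux–Johnson oxidation, in which the unhindered 1,1-disubstituted alkene should be dihydroxylated in preference to the trisubstituted ring alkene flanked by the silyloxy group and the diol is cleaved to the methyl ketone; no new stereocentre.

Step 4
Reactants: 5 methyl ketone
Product: 8 1-[(3R)-3-{[tert-butyl(dimethyl)silyl]oxy}-4-methylcyclohex-4-en-1-ylidene]ethyl trifluoromethanesulfonate (E/Z mixture), via trimethylsilyl enol ether 6 (not isolated), via lithium enolate 7 (not isolated)
Conditions: TMSCl, NaI, Et3N, MeCN, 25 °C; pentane extraction, concentrate; MeLi, THF, 0 °C; PhNTf2, −78 → 0 °C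
Reagents that add atoms: N-phenylbis(trifluoromethanesulfonimide), O=S(=O)(N(c1ccccc1)S(=O)(=O)C(F)(F)F)C(F)(F)F
Why: Equilibrating enol silylation (iodotrimethylsilane made in situ, amine present) should favour the more substituted exocyclic silyl enol ether, methyllithium releases the regiodefined enolate and O-triflation gives the tetrasubstituted enol triflate; the old carvone centre is erased by design and the E/Z ratio is irrelevant.

Step 5
Reactants: 8 enol triflate
Product: 9 2-[(3R)-3-{[tert-butyl(dimethyl)silyl]oxy}-4-methylcyclohex-4-en-1-ylidene]propan-1-ol (E/Z mixture)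
Conditions: Bu3SnCH2OH, Pd(PPh3)4 (cat.), LiCl, 1,4-dioxane, 95 °C
Reagents that add atoms: (tributylstannyl)methanol, CCCC[Sn](CCCC)(CCCC)CO
Why: Stille cross-coupling of the vinyl triflate transfers the hydroxymethyl group with retention of the alkene position; no stereocentre is formed.

Step 6
Reactants: 10 (R)-(+)-citronellal, (3R)-3,7-dimethyloct-6-enal
Product: 11 (6R)-8,8-dimethoxy-2,6-dimethyloct-2-ene
Conditions: HC(OMe)3, MeOH, PPTS (cat.), 25 °C
Reagents that add atoms: trimethyl orthoformate, COC(OC)OC; methanol, CO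
Why: Acid-catalysed acetalisation with orthoformate as water scavenger masks the aldehyde under conditions mild enough to avoid the carbonyl-ene cyclisation of citronellal; the methyl-bearing centre is untouched.

Step 7
Reactants: 11 citronellal dimethyl acetal
Product: 12 (2E,6R)-8,8-dimethoxy-2,6-dimethyloct-2-en-1-ol
Conditions: SeO2 (cat.), t-BuOOH, CH2Cl2, 25 °C
Reagents that add atoms: selenium dioxide, O=[Se]=O (catalytic oxygen transfer); tert-butyl hydroperoxide, CC(C)(C)OO (terminal oxidant)
Why: Riley allylic oxidation (ene reaction, then [2,3]-sigmatropic shift) should hydroxylate the E-methyl group of the trisubstituted alkene selectively, giving the (E)-allylic alcohol; no sp3 stereocentre is formed.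

Step 8
Reactants: 12 (E)-allylic alcohol
Product: 13 (2S,6R)-8,8-dimethoxy-2,6-dimethyloctan-1-ol
Conditions: H2 (50 bar), [Ir(cod)(tBu-PHOX)][B(C6H3-3,5-(CF3)2)4] (1 mol %, the enantiomer that gives the (2S) product), CH2Cl2, 25 °C
Reagents that add atoms: none
Why: Iridium-catalysed asymmetric hydrogenation of an (E)-2-methylalk-2-en-1-ol with a chiral P,N ligand; the new (2S) methyl centre is set by the catalyst, the remote C6 centre playing no part.

Step 9
Reactants: 13 saturated alcohol
Product: 14 (2S,6R)-8,8-dimethoxy-2,6-dimethyloctyl acetate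
Conditions: Ac2O, pyridine, DMAP (cat.), CH2Cl2, 25 °C
Reagents that add atoms: acetic anhydride, CC(=O)OC(C)=O
Why: DMAP-catalysed acylation installs the acetate of the target early, since every later step should tolerate it.

Step 10
Reactants: 14 acetal acetate
Product: 15 (2S,6R)-8-methoxy-2,6-dimethyloct-7-en-1-yl acetate (E/Z mixture)
Conditions: TMSOTf, i-Pr2NEt, CH2Cl2, −20 → 25 °C
Reagents that add atoms: none
Why: Acetal-to-enol-ether conversion, in which the silyl triflate ionises one methoxy group and the hindered amine deprotonates the oxocarbenium ion; alkene geometry is irrelevant.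

Step 11
Reactants: 9 exocyclic allylic alcohol; 15 methyl enol ether
Product: 17 (2S,6R)-8-({2-[(3R)-3-{[tert-butyl(dimethyl)silyl]oxy}-4-methylcyclohex-4-en-1-ylidene]propyl}oxy)-2,6-dimethyloct-7-en-1-yl acetate (E/Z at both the enol ether and the exocyclic alkene), via mixed methyl acetal 16 (not isolated)
Conditions: PPTS (cat.), CH2Cl2, 0 °C; then Et3N, TMSOTf, −20 → 0 °C
Reagents that add atoms: none
Why: Acid-catalysed Markovnikov addition of the alcohol to the enol ether gives the mixed acetal, from which silyl triflate and amine should remove the less hindered methoxy group (the same acetal-to-enol-ether elimination), leaving the allyl vinyl ether; no stereocentre is set.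

Step 12
Reactants: 17 allyl vinyl ether
Product: 20 (2S,6R)-6-[(1R,4S,5S,9R)-9-{[tert-butyl(dimethyl)silyl]oxy}-4,8-dimethyl-2-oxospiro[4.5]dec-7-en-1-yl]-2-methylheptyl acetate, via quaternary pentenal 18 (not isolated), via C1-epimeric spiroketone 19 (not isolated)
Conditions: n-heptane (base-washed sealed tube), 170 °C; cool to 25 °C, [Rh(Me-DuPHOS)(acetone)2]PF6 (5 mol %, whichever enantiomer leads to the (4S) spiroketone), acetone, 25 → 40 °C; then DBU (cat.), 60 °C
Reagents that add atoms: none
Why: Heating should trigger a chair-like [3,3]-sigmatropic Claisen rearrangement that bonds C1 to the exocyclic alkene carbon C5 on the ring face opposite the pseudoaxial C9 silyloxy group and releases aldehyde 18, whose new quaternary C5 carries a formyl-bearing methine (C1–C2) and an isopropenyl group (C4=C3), a 4-methylpent-4-enal. The cationic monovalent rhodium complex then adds oxidatively into the aldehyde C–H bond, the acyl hydride inserts the 1,1-disubstituted alkene (H to C4, Rh to C3) and reductive elimination from the six-membered acylrhodacycle forms the C2–C3 bond; the closest known reaction types are the tandem Claisen rearrangement/hydroacylation of allyl vinyl ethers to cyclopentanones (spiro cases included) and the chiral diphosphine–rhodium cyclisation of 4-substituted pent-4-enals. The only ring closed is the cyclopentanone, formally a 5-endo-trig closure that runs through the rhodacycle, with C2 as acyl carbon and C3 as terminal alkene carbon. C5 is set by the C9 stereocentre (A1,2 strain with the C8 methyl holds the silyloxy group pseudoaxial and C7 is sp2, so C1 enters anti to it), C4 is set by the chiral diphosphine on rhodium, and C1 is set last by DBU equilibration alpha to the new ketone, which should funnel the C1 epimers that arise from the E/Z mixtures of both alkenes of 17 into the isomer with the bulky side chain trans to the C4 methyl (in the cis isomer both groups crowd the same ring methylene, C10). The step needs face selectivity in the sigmatropic shift, five- over four-membered ketone formation and no decarbonylation; these should be secured by the silyloxy group, by the 4-pentenal geometry (the trisubstituted ring alkene is only a 5-hexenal partner and inert) and by the chelating diphosphine on the alpha-branched aldehyde.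

Step 13
Reactants: 20 spiroketone
Product: 22 (2S,6R)-6-[(1R,4S,5S,9R)-9-{[tert-butyl(dimethyl)silyl]oxy}-4,8-dimethylspiro[4.5]dec-7-en-1-yl]-2-methylheptyl acetate, via C2 tosylhydrazone 21 (not isolated)
Conditions: TsNHNH2, EtOH, 60 °C; concentrate; catecholborane, CHCl3, 0 → 25 °C; NaOAc·3H2O, 60 °C
Reagents that add atoms: none
Why: Caglioti-type deoxygenation, in which catecholborane reduces the tosylhydrazone C=N and acetate triggers loss of sulfinate and dinitrogen, replaces C=O by CH2 under near-neutral conditions that should leave the C1 configuration, the silyl ether, the acetate and the ring alkene untouched.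

Step 14
Reactants: 22 deoxygenated silyl ether
Product: 23 (2S,6R)-6-[(1R,4S,5S,9R)-9-hydroxy-4,8-dimethylspiro[4.5]dec-7-en-1-yl]-2-methylheptyl acetate (C9 epimer of the target)
Conditions: Bu4NF, AcOH, THF, 25 °C
Reagents that add atoms: none
Why: Fluoride-mediated desilylation, buffered with acetic acid so that the acetate neither migrates nor hydrolyses, frees the C9 alcohol.

Step 15
Reactants: 23 C9-epimeric alcohol
Product: 24 (1R,4S,5S,9S)-1-[(2R,6S)-7-acetoxy-6-methylheptan-2-yl]-4,8-dimethylspiro[4.5]dec-7-en-9-yl chloroacetate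
Conditions: ClCH2CO2H, PPh3, DIAD, toluene, 0 → 25 °C
Reagents that add atoms: chloroacetic acid, OC(=O)CCl
Why: Mitsunobu reaction, in which chloroacetate displaces the alkoxyphosphonium ion in an SN2 step with inversion, sets the final (9S) configuration; chloroacetic acid suits hindered carbinols and is removable beside an acetate.

Step 16
Reactants: 24 chloroacetate
Product: 25 (2S,6R)-6-[(1R,4S,5S,9S)-9-hydroxy-4,8-dimethylspiro[4.5]dec-7-en-1-yl]-2-methylheptyl acetate (target)
Conditions: thiourea, NaHCO3, EtOH, 50 °C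
Reagents that add atoms: none
Why: Selective dechloroacetylation, in which thiourea is alkylated at sulfur and cyclises onto the ester carbonyl, should release the secondary alcohol while the primary acetate survives.

**Compound list**

1 | (R)-(−)-carvone, (5R)-2-methyl-5-(prop-1-en-2-yl)cyclohex-2-en-1-one | CC1=CC[C@@H](C(C)=C)CC1=O | starting material
2 | (1R,5R)-cis-carveol | CC1=CC[C@@H](C(C)=C)C[C@H]1O | intermediate
3 | tert-butyl(dimethyl){[(1R,5R)-2-methyl-5-(prop-1-en-2-yl)cyclohex-2-en-1-yl]oxy}silane | CC1=CC[C@@H](C(C)=C)C[C@H]1O[Si](C)(C)C(C)(C)C | intermediate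
4 | 2-[(1R,5R)-5-{[tert-butyl(dimethyl)silyl]oxy}-4-methylcyclohex-3-en-1-yl]propane-1,2-diol (C2 epimers) | CC1=CC[C@@H](C(C)(O)CO)C[C@H]1O[Si](C)(C)C(C)(C)C | intermediate
5 | 1-[(1R,5R)-5-{[tert-butyl(dimethyl)silyl]oxy}-4-methylcyclohex-3-en-1-yl]ethan-1-one | CC1=CC[C@@H](C(C)=O)C[C@H]1O[Si](C)(C)C(C)(C)C | intermediate
6 | tert-butyl(dimethyl)[((1R)-2-methyl-5-{1-[(trimethylsilyl)oxy]ethylidene}cyclohex-2-en-1-yl)oxy]silane (E/Z) | CC1=CCC(=C(C)O[Si](C)(C)C)C[C@H]1O[Si](C)(C)C(C)(C)C | intermediate
7 | lithium 1-[(3R)-3-{[tert-butyl(dimethyl)silyl]oxy}-4-methylcyclohex-4-en-1-ylidene]ethan-1-olate | CC1=CCC(=C(C)[O-])C[C@H]1O[Si](C)(C)C(C)(C)C.[Li+] | intermediate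
8 | 1-[(3R)-3-{[tert-butyl(dimethyl)silyl]oxy}-4-methylcyclohex-4-en-1-ylidene]ethyl trifluoromethanesulfonate (E/Z) | CC1=CCC(=C(C)OS(=O)(=O)C(F)(F)F)C[C@H]1O[Si](C)(C)C(C)(C)C | intermediate
9 | 2-[(3R)-3-{[tert-butyl(dimethyl)silyl]oxy}-4-methylcyclohex-4-en-1-ylidene]propan-1-ol (E/Z) | CC1=CCC(=C(C)CO)C[C@H]1O[Si](C)(C)C(C)(C)C | intermediate
10 | (R)-(+)-citronellal, (3R)-3,7-dimethyloct-6-enal | CC(C)=CCC[C@@H](C)CC=O | starting material
11 | (6R)-8,8-dimethoxy-2,6-dimethyloct-2-ene | CC(C)=CCC[C@@H](C)CC(OC)OC | intermediate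
12 | (2E,6R)-8,8-dimethoxy-2,6-dimethyloct-2-en-1-ol | OC/C(C)=C/CC[C@@H](C)CC(OC)OC | intermediate
13 | (2S,6R)-8,8-dimethoxy-2,6-dimethyloctan-1-ol | OC[C@@H](C)CCC[C@@H](C)CC(OC)OC | intermediate
14 | (2S,6R)-8,8-dimethoxy-2,6-dimethyloctyl acetate | CC(=O)OC[C@@H](C)CCC[C@@H](C)CC(OC)OC | intermediate
15 | (2S,6R)-8-methoxy-2,6-dimethyloct-7-en-1-yl acetate (E/Z) | CC(=O)OC[C@@H](C)CCC[C@@H](C)C=COC | intermediate
16 | (2S,6R)-8-({2-[(3R)-3-{[tert-butyl(dimethyl)silyl]oxy}-4-methylcyclohex-4-en-1-ylidene]propyl}oxy)-8-methoxy-2,6-dimethyloctyl acetate (isomer mixture) | CC(=O)OC[C@@H](C)CCC[C@@H](C)CC(OC)OCC(C)=C1CC=C(C)[C@@H](C1)O[Si](C)(C)C(C)(C)C | intermediate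
17 | (2S,6R)-8-({2-[(3R)-3-{[tert-butyl(dimethyl)silyl]oxy}-4-methylcyclohex-4-en-1-ylidene]propyl}oxy)-2,6-dimethyloct-7-en-1-yl acetate (E/Z at both alkenes) | CC(=O)OC[C@@H](C)CCC[C@@H](C)C=COCC(C)=C1CC=C(C)[C@@H](C1)O[Si](C)(C)C(C)(C)C | intermediate
18 | (2S,6R)-7-[(1R,5R)-5-{[tert-butyl(dimethyl)silyl]oxy}-4-methyl-1-(prop-1-en-2-yl)cyclohex-3-en-1-yl]-2,6-dimethyl-8-oxooctyl acetate (C7 epimers) | CC(=O)OC[C@@H](C)CCC[C@@H](C)C(C=O)[C@@]1(C(C)=C)CC=C(C)[C@@H](C1)O[Si](C)(C)C(C)(C)C | intermediate
19 | (2S,6R)-6-[(4S,5S,9R)-9-{[tert-butyl(dimethyl)silyl]oxy}-4,8-dimethyl-2-oxospiro[4.5]dec-7-en-1-yl]-2-methylheptyl acetate (C1 epimers) | CC(=O)OC[C@@H](C)CCC[C@@H](C)C1C(=O)C[C@H](C)[C@@]12CC=C(C)[C@H](O[Si](C)(C)C(C)(C)C)C2 | intermediate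
20 | (2S,6R)-6-[(1R,4S,5S,9R)-9-{[tert-butyl(dimethyl)silyl]oxy}-4,8-dimethyl-2-oxospiro[4.5]dec-7-en-1-yl]-2-methylheptyl acetate | CC(=O)OC[C@@H](C)CCC[C@@H](C)[C@H]1C(=O)C[C@H](C)[C@@]12CC=C(C)[C@H](O[Si](C)(C)C(C)(C)C)C2 | intermediate
21 | 4-methylbenzenesulfonylhydrazone of 20 at C2 | CC(=O)OC[C@@H](C)CCC[C@@H](C)[C@H]1C(=NNS(=O)(=O)c3ccc(C)cc3)C[C@H](C)[C@@]12CC=C(C)[C@H](O[Si](C)(C)C(C)(C)C)C2 | intermediate
22 | (2S,6R)-6-[(1R,4S,5S,9R)-9-{[tert-butyl(dimethyl)silyl]oxy}-4,8-dimethylspiro[4.5]dec-7-en-1-yl]-2-methylheptyl acetate | CC(=O)OC[C@@H](C)CCC[C@@H](C)[C@H]1CC[C@H](C)[C@@]12CC=C(C)[C@H](O[Si](C)(C)C(C)(C)C)C2 | intermediate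
23 | (2S,6R)-6-[(1R,4S,5S,9R)-9-hydroxy-4,8-dimethylspiro[4.5]dec-7-en-1-yl]-2-methylheptyl acetate | CC(=O)OC[C@@H](C)CCC[C@@H](C)[C@H]1CC[C@H](C)[C@@]12CC=C(C)[C@H](O)C2 | intermediate
24 | (1R,4S,5S,9S)-1-[(2R,6S)-7-acetoxy-6-methylheptan-2-yl]-4,8-dimethylspiro[4.5]dec-7-en-9-yl chloroacetate | CC(=O)OC[C@@H](C)CCC[C@@H](C)[C@H]1CC[C@H](C)[C@@]12CC=C(C)[C@@H](OC(=O)CCl)C2 | intermediate
25 | (2S,6R)-6-[(1R,4S,5S,9S)-9-hydroxy-4,8-dimethylspiro[4.5]dec-7-en-1-yl]-2-methylheptyl acetate | CC(=O)OC[C@@H](C)CCC[C@@H](C)[C@H]1CC[C@H](C)[C@@]12CC=C(C)[C@@H](O)C2 | target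

**Step count**

Total step count: 16. Longest linear sequence: 11 steps (steps 1–5, then 11–16; the citronellal branch, steps 6–10 then 11–16, is equally long).

**Steps most likely to fail**

Step 12. The sigmatropic shift may lose face selectivity at the exocyclic alkene. The hindered alpha-branched aldehyde may decarbonylate or fail to insert the isopropenyl alkene. Catalyst control at C4 may be overridden by the substrate, or the equilibration at C1 may be poorly biased. The fallback sets out from 18 (isolated after the thermal stage) and returns at 22, closing the same C2–C3 bond as an alkene. NaBH4 in MeOH reduces 18 to (2S,6R)-7-[(1R,5R)-5-{[tert-butyl(dimethyl)silyl]oxy}-4-methyl-1-(prop-1-en-2-yl)cyclohex-3-en-1-yl]-8-hydroxy-2,6-dimethyloctyl acetate F1. Hydroboration of the isopropenyl group with 9-BBN and oxidation with NaBO3 gives (2S,6R)-7-[(1S,5R)-5-{[tert-butyl(dimethyl)silyl]oxy}-1-(1-hydroxypropan-2-yl)-4-methylcyclohex-3-en-1-yl]-8-hydroxy-2,6-dimethyloctyl acetate F2. Swern oxidation gives (2S,6R)-7-[(1S,5R)-5-{[tert-butyl(dimethyl)silyl]oxy}-4-methyl-1-(1-oxopropan-2-yl)cyclohex-3-en-1-yl]-2,6-dimethyl-8-oxooctyl acetate F3, whose two formyl-bearing centres are equilibrated with DBU. Intramolecular McMurry coupling (TiCl3(DME)1.5, Zn–Cu couple, DME, reflux) gives (2S,6R)-6-[(1S,4S,5S,9R)-9-{[tert-butyl(dimethyl)silyl]oxy}-4,8-dimethylspiro[4.5]deca-2,7-dien-1-yl]-2-methylheptyl acetate F4. Diimide (potassium azodicarboxylate, AcOH, MeOH) should reduce the strained cis-disubstituted cyclopentene in preference to the trisubstituted ring alkene and give 22, so that step 13 is no longer needed.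

Step 4. Enolisation may run towards the acetyl methyl group instead of the ring methine, which would place the triflate on a terminal alkene. The fallback sets out from 1 and returns at 9, building the exocyclic alkene by olefination of a ring ketone so that its position is unambiguous. Ozonolysis of the isopropenyl group of 1 in MeOH/CH2Cl2 followed by Criegee rearrangement (Ac2O, Et3N, DMAP) gives (1R)-4-methyl-5-oxocyclohex-3-en-1-yl acetate F5. Luche reduction gives (1R,5R)-5-hydroxy-4-methylcyclohex-3-en-1-yl acetate F6. Silylation (TBSCl, imidazole) gives (1R,5R)-5-{[tert-butyl(dimethyl)silyl]oxy}-4-methylcyclohex-3-en-1-yl acetate F7. Methanolysis (K2CO3, MeOH) gives (1R,5R)-5-{[tert-butyl(dimethyl)silyl]oxy}-4-methylcyclohex-3-en-1-ol F8. Dess–Martin oxidation (NaHCO3 buffer) gives (5R)-5-{[tert-butyl(dimethyl)silyl]oxy}-4-methylcyclohex-3-en-1-one F9. Wittig olefination with Ph3P=C(CH3)CO2Et (toluene, 90 °C, base-free to avoid loss of silanol and aromatisation) gives ethyl 2-[(3R)-3-{[tert-butyl(dimethyl)silyl]oxy}-4-methylcyclohex-4-en-1-ylidene]propanoate F10. Reduction with i-Bu2AlH gives 9.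

Step 15. SN2′ attack at C7 or elimination to the diene may compete with direct displacement at the hindered allylic carbinol. The fallback sets out from 23 and returns at 25, replacing the substitution by oxidation and catalyst-controlled reduction. Dess–Martin oxidation gives (2S,6R)-6-[(1R,4S,5S)-4,8-dimethyl-9-oxospiro[4.5]dec-7-en-1-yl]-2-methylheptyl acetate F11. Corey–Bakshi–Shibata reduction ((R)-2-methyl-CBS-oxazaborolidine, catecholborane, toluene, −78 °C; the alkenyl carbon C8 acting as the large group) should give 25 directly, so that step 16 is no longer needed.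

**Further compounds**

F1 | step 12 | (2S,6R)-7-[(1R,5R)-5-{[tert-butyl(dimethyl)silyl]oxy}-4-methyl-1-(prop-1-en-2-yl)cyclohex-3-en-1-yl]-8-hydroxy-2,6-dimethyloctyl acetate (C7 epimers) | CC(=O)OC[C@@H](C)CCC[C@@H](C)C(CO)[C@@]1(C(C)=C)CC=C(C)[C@@H](C1)O[Si](C)(C)C(C)(C)C
F2 | step 12 | (2S,6R)-7-[(1S,5R)-5-{[tert-butyl(dimethyl)silyl]oxy}-1-(1-hydroxypropan-2-yl)-4-methylcyclohex-3-en-1-yl]-8-hydroxy-2,6-dimethyloctyl acetate (epimers at both methine carbons next to CH2OH) | CC(=O)OC[C@@H](C)CCC[C@@H](C)C(CO)[C@@]1(C(C)CO)CC=C(C)[C@@H](C1)O[Si](C)(C)C(C)(C)C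
F3 | step 12 | (2S,6R)-7-[(1S,5R)-5-{[tert-butyl(dimethyl)silyl]oxy}-4-methyl-1-(1-oxopropan-2-yl)cyclohex-3-en-1-yl]-2,6-dimethyl-8-oxooctyl acetate | CC(=O)OC[C@@H](C)CCC[C@@H](C)C(C=O)[C@@]1(C(C)C=O)CC=C(C)[C@@H](C1)O[Si](C)(C)C(C)(C)C
F4 | step 12 | (2S,6R)-6-[(1S,4S,5S,9R)-9-{[tert-butyl(dimethyl)silyl]oxy}-4,8-dimethylspiro[4.5]deca-2,7-dien-1-yl]-2-methylheptyl acetate | CC(=O)OC[C@@H](C)CCC[C@@H](C)[C@H]1C=C[C@H](C)[C@@]12CC=C(C)[C@H](O[Si](C)(C)C(C)(C)C)C2
F5 | step 4 | (1R)-4-methyl-5-oxocyclohex-3-en-1-yl acetate | CC1=CC[C@@H](OC(C)=O)CC1=O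
F6 | step 4 | (1R,5R)-5-hydroxy-4-methylcyclohex-3-en-1-yl acetate | CC1=CC[C@@H](OC(C)=O)C[C@H]1O
F7 | step 4 | (1R,5R)-5-{[tert-butyl(dimethyl)silyl]oxy}-4-methylcyclohex-3-en-1-yl acetate | CC1=CC[C@@H](OC(C)=O)C[C@H]1O[Si](C)(C)C(C)(C)C
F8 | step 4 | (1R,5R)-5-{[tert-butyl(dimethyl)silyl]oxy}-4-methylcyclohex-3-en-1-ol | CC1=CC[C@@H](O)C[C@H]1O[Si](C)(C)C(C)(C)C
F9 | step 4 | (5R)-5-{[tert-butyl(dimethyl)silyl]oxy}-4-methylcyclohex-3-en-1-one | CC1=CCC(=O)C[C@H]1O[Si](C)(C)C(C)(C)C
F10 | step 4 | ethyl 2-[(3R)-3-{[tert-butyl(dimethyl)silyl]oxy}-4-methylcyclohex-4-en-1-ylidene]propanoate (E/Z) | CCOC(=O)C(C)=C1CC=C(C)[C@@H](C1)O[Si](C)(C)C(C)(C)C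
F11 | step 15 | (2S,6R)-6-[(1R,4S,5S)-4,8-dimethyl-9-oxospiro[4.5]dec-7-en-1-yl]-2-methylheptyl acetate | CC(=O)OC[C@@H](C)CCC[C@@H](C)[C@H]1CC[C@H](C)[C@@]12CC=C(C)C(=O)C2
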